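**Plan**

1. Cuts: the two ester C–O bonds (O8–acetyl, O11–angeloyl); the C1=C10 double bond, reopened by placing SO2 between C1 and C10 (eleven-membered sulfone); the S–C1 and S–C10 bonds; C8–C9; C6–C7 together with the lactone bond O6–C12.
2. Forward order: the γ-lactone is made first (anti aldol, lactonization), the eleven-membered thiacycle is closed onto it by S-alkylation, ring contraction then gives the ten-membered carbocycle, and the two esters come last.
3. Enabling feature: the ten-membered ring carries a (Z)-trisubstituted C1=C10 olefin remote from the cis-fused C6–C7 lactone junction. C1 and C10 can serve as the two α-carbons of a sulfone, and the cis junction holds both side arms on one face of the lactone so that the eleven-membered ring can close.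
4. Stereochemistry: C11 is bought with (S)-citramalic acid; C6 and C7 come from an auxiliary-controlled anti aldol (anti pair = cis lactone); C8 from a reagent-controlled ketone reduction in the Felkin–Anh sense; (E)-C4=C5 from syn-carboalumination; (Z)-C1=C10 from the ring contraction.

Key step: step 13

Remark: atom numbers are those of the germacrane skeleton (ring C1–C10, C11–C13 on C7, C14 on C10, C15 on C4). C10 is formed without control in step 8, so 17–24 are carried as C10 epimers that converge in step 13 and their SMILES leave C10 open.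

Step 1
Reactants: 1 5-chloropent-1-yne
Product: 4 (2E)-6-chloro-3-methylhex-2-en-1-ol, via alkenylalane 2 (not isolated), via lithium aluminate 3 (not isolated)
Conditions: Me3Al, (C5H5)2ZrCl2 (cat.), CH2Cl2, 0 to 23 °C; n-BuLi, THF, −78 °C; (CH2O)n, −78 to 23 °C; aq. HCl
Reagents that add atoms: trimethylaluminium C[Al](C)C; paraformaldehyde (as formaldehyde) C=O
Why: Negishi zirconium-catalysed carboalumination adds methyl and aluminium syn across the terminal alkyne with methyl on the internal carbon, and the aluminate is hydroxymethylated with retention, so only the (E)-trisubstituted olefin (future C4=C5 with C15) should form.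

Step 2
Reactants: 4 (2E)-6-chloro-3-methylhex-2-en-1-ol
Product: 5 (2E)-6-chloro-3-methylhex-2-enal
Conditions: MnO2, CH2Cl2, 23 °C
Reagents that add atoms: none
Why: Allylic oxidation with MnO2 is selective for the allylic alcohol and should leave the alkyl chloride and the (E)-geometry untouched.

Step 3
Reactants: 6 (S)-citramalic acid
Product: 7 2-[(4S)-2,2,4-trimethyl-5-oxo-1,3-dioxolan-4-yl]acetic acid
Conditions: 2,2-dimethoxypropane, pyridinium p-toluenesulfonate (cat.), CH2Cl2, 23 °C
Reagents that add atoms: 2,2-dimethoxypropane COC(C)(C)OC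
Why: Acid-catalysed acetalization (dioxolanone formation) engages only the α-hydroxy acid unit, which masks O11 and C12 together, leaves the C8 carboxyl free and does not touch the bought C11 stereocentre.

Step 4
Reactants: 7 2-[(4S)-2,2,4-trimethyl-5-oxo-1,3-dioxolan-4-yl]acetic acid; 8 (4R)-4-benzyl-1,3-oxazolidin-2-one
Product: 10 (4R)-4-benzyl-3-{2-[(4S)-2,2,4-trimethyl-5-oxo-1,3-dioxolan-4-yl]acetyl}-1,3-oxazolidin-2-one, via mixed pivalic anhydride 9 (not isolated)
Conditions: t-BuCOCl, Et3N, THF, −20 °C; then 8, LiCl, 23 °C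
Reagents that add atoms: none
Why: N-Acylation of the oxazolidinone through the mixed pivalic anhydride occurs at the unhindered acyl carbonyl and installs the auxiliary that will control C6 and C7.

Step 5
Reactants: 10 (4R)-4-benzyl-3-{2-[(4S)-2,2,4-trimethyl-5-oxo-1,3-dioxolan-4-yl]acetyl}-1,3-oxazolidin-2-one; 5 (2E)-6-chloro-3-methylhex-2-enal
Product: 13 (4R)-4-benzyl-3-{(2S,3R,4S)-2-[(1E)-5-chloro-2-methylpent-1-en-1-yl]-4-hydroxy-4-methyl-5-oxooxolane-3-carbonyl}-1,3-oxazolidin-2-one, via silyl ether 11 (not isolated), via hydroxy imide 12 (not isolated)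
Conditions: MgCl2 (cat.), Et3N, Me3SiCl, EtOAc, 23 °C; then pyridinium p-toluenesulfonate, MeOH, 23 to 40 °C
Reagents that add atoms: none
Why: Evans magnesium-halide-catalysed direct anti aldol: the chelated (Z)-magnesium enolate reacts through a boat transition state on the face away from the benzyl group of the (R)-auxiliary, which should set C7 and C6 in an anti relationship with the absolute sense shown, and after desilylation the C6 hydroxyl transacylates the dioxolanone (5-exo-trig) with loss of acetone, the anti pair mapping onto the cis-disubstituted lactone.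

Step 6
Reactants: 13 (4R)-4-benzyl-3-{(2S,3R,4S)-2-[(1E)-5-chloro-2-methylpent-1-en-1-yl]-4-hydroxy-4-methyl-5-oxooxolane-3-carbonyl}-1,3-oxazolidin-2-one
Product: 14 S-ethyl (2S,3R,4S)-2-[(1E)-5-chloro-2-methylpent-1-en-1-yl]-4-hydroxy-4-methyl-5-oxooxolane-3-carbothioate
Conditions: EtSH, n-BuLi, THF, 0 °C
Reagents that add atoms: ethanethiol CCS
Why: Thiolate transacylation of the exocyclic imide carbonyl (thioester formation) releases the auxiliary under conditions too weakly basic to epimerize C7 or to start a retro-aldol at C11, and at 0 °C it should outrun SN2 attack on the primary chloride.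

Step 7
Reactants: 14 S-ethyl (2S,3R,4S)-2-[(1E)-5-chloro-2-methylpent-1-en-1-yl]-4-hydroxy-4-methyl-5-oxooxolane-3-carbothioate; 15 (E)-prop-1-en-1-ylboronic acid
Product: 16 (3S,4R,5S)-4-[(2E)-but-2-enoyl]-5-[(1E)-5-chloro-2-methylpent-1-en-1-yl]-3-hydroxy-3-methyloxolan-2-one
Conditions: Pd2(dba)3 (cat.), P(2-furyl)3, CuO2C(C4H3S) (cuprous thiophene-2-carboxylate), THF, 50 °C
Reagents that add atoms: none
Why: Liebeskind–Srogl thioester–boronic acid coupling runs under neutral conditions with retention of the (E)-alkenyl geometry, so the ketone should form without epimerization at C7 or opening of the lactone.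

Step 8
Reactants: 16 (3S,4R,5S)-4-[(2E)-but-2-enoyl]-5-[(1E)-5-chloro-2-methylpent-1-en-1-yl]-3-hydroxy-3-methyloxolan-2-one
Product: 17 (3S,4R,5S)-4-[3-(acetylsulfanyl)butanoyl]-5-[(1E)-5-chloro-2-methylpent-1-en-1-yl]-3-hydroxy-3-methyloxolan-2-one (C10 epimers)
Conditions: AcSH, Et3N (cat.), CH2Cl2, 0 °C
Reagents that add atoms: thioacetic acid CC(=O)S
Why: Conjugate (thia-Michael) addition of thioacetic acid to the enone places sulfur on C10 under essentially non-basic conditions; C10 is not controlled and need not be, because it becomes sp2 in step 13.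

Step 9
Reactants: 17 (3S,4R,5S)-4-[3-(acetylsulfanyl)butanoyl]-5-[(1E)-5-chloro-2-methylpent-1-en-1-yl]-3-hydroxy-3-methyloxolan-2-one (C10 epimers)
Product: 18 (3S,4R,5S)-4-[(1S)-3-(acetylsulfanyl)-1-hydroxybutyl]-5-[(1E)-5-chloro-2-methylpent-1-en-1-yl]-3-hydroxy-3-methyloxolan-2-one (C10 epimers)
Conditions: (R)-1-methyl-3,3-diphenyltetrahydro-1H,3H-pyrrolo[1,2-c][1,3,2]oxazaborole (cat.), catecholborane, toluene, −78 °C
Reagents that add atoms: none
Why: Corey–Bakshi–Shibata reduction: with the branched C7 side as the large group the (R)-catalyst should deliver hydride to give (8S), the same sense as Felkin–Anh attack anti to the quaternary C11 substituent on C7, and the neutral borane leaves thioester, lactone and olefin alone.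

Step 10
Reactants: 18 (3S,4R,5S)-4-[(1S)-3-(acetylsulfanyl)-1-hydroxybutyl]-5-[(1E)-5-chloro-2-methylpent-1-en-1-yl]-3-hydroxy-3-methyloxolan-2-one (C10 epimers)
Product: 19 (3S,4S,5S)-4-[(1S)-3-(acetylsulfanyl)-1-(tert-butyldimethylsilyloxy)butyl]-5-[(1E)-5-chloro-2-methylpent-1-en-1-yl]-3-hydroxy-3-methyloxolan-2-one (C10 epimers)
Conditions: t-BuMe2SiOTf, 2,6-lutidine, CH2Cl2, −78 °C
Reagents that add atoms: tert-butyldimethylsilyl trifluoromethanesulfonate CC(C)(C)[Si](C)(C)OS(=O)(=O)C(F)(F)F
Why: Silyl ether formation at −78 °C selects the secondary C8 hydroxyl over the hindered tertiary C11 hydroxyl, and blocking O8 prevents later migration of the lactone from O6 to O8.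

Step 11
Reactants: 19 (3S,4S,5S)-4-[(1S)-3-(acetylsulfanyl)-1-(tert-butyldimethylsilyloxy)butyl]-5-[(1E)-5-chloro-2-methylpent-1-en-1-yl]-3-hydroxy-3-methyloxolan-2-one (C10 epimers)
Product: 21 (4E,6S,7S,8S,11S)-8-(tert-butyldimethylsilyloxy)-11-hydroxy-1,10-epithio-1,10-secogermacr-4-en-12,6-olide (C10 epimers), via thiol 20 (not isolated)
Conditions: Cs2CO3, MeOH, NaI (cat.), degassed DMF (0.002 M), 40 °C
Reagents that add atoms: none
Why: Methanolysis of the thioacetate frees the thiolate, which closes the eleven-membered ring by intramolecular SN2 thioetherification at C1 (iodide-assisted, high dilution), helped by the cis lactone that holds both arms on one face.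

Step 12
Reactants: 21 (4E,6S,7S,8S,11S)-8-(tert-butyldimethylsilyloxy)-11-hydroxy-1,10-epithio-1,10-secogermacr-4-en-12,6-olide (C10 epimers)
Product: 22 (4E,6S,7S,8S,11S)-8-(tert-butyldimethylsilyloxy)-11-hydroxy-1,10-epithio-1,10-secogermacr-4-en-12,6-olide S,S-dioxide (C10 epimers)
Conditions: (NH4)6Mo7O24·4H2O (cat.), 30% H2O2, EtOH, 0 to 23 °C
Reagents that add atoms: hydrogen peroxide OO
Why: Molybdate-catalysed peroxide oxidation is chemoselective for sulfide to sulfone and should not epoxidize the isolated trisubstituted olefin or affect the tertiary alcohol.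

Step 13
Reactants: 22 (4E,6S,7S,8S,11S)-8-(tert-butyldimethylsilyloxy)-11-hydroxy-1,10-epithio-1,10-secogermacr-4-en-12,6-olide S,S-dioxide (C10 epimers)
Product: 25 (1(10)Z,4E,6S,7S,8S,11S)-8-(tert-butyldimethylsilyloxy)-11-hydroxygermacra-1(10),4-dien-12,6-olide, via bromo sulfone 23 (not isolated), via episulfone 24 (not isolated)
Conditions: CBr2F2, KOH/Al2O3, t-BuOH–CH2Cl2, 0 to 10 °C; aq. citric acid
Reagents that add atoms: none
Why: Halophilic attack of the C1 sulfonyl carbanion on CBr2F2 gives the α-bromo sulfone 23; deprotonation at C10 and intramolecular 1,3-displacement of bromide (3-exo-tet) closes the C1–C10 bond as the thiirane 1,1-dioxide 24, which loses SO2 in a stereospecific cheletropic step. The closest known reaction type is the Ramberg–Bäcklund ring contraction of medium-ring cyclic sulfones under Chan's halogenative conditions, which turns an eleven-membered sulfone into a ten-membered cycloalkene. The ten-membered carbocycle is thus closed by a transannular 1,3-elimination inside the eleven-membered ring followed by extrusion of the one-atom bridge; no new stereocentre remains in 25, and C6, C7, C8 and C11 are not touched. The step must deliver the (Z)-C1=C10 olefin: the episulfone should form kinetically with C2 and C9 cis on the three-membered ring (the trans-fused bicycle would put a second trans double bond into a ring that already holds (E)-C4=C5), and SO2 loss retains that geometry. It must also spare the rest: the lactone has no α-hydrogen because C11 is quaternary, the C8 silyloxy group is γ to sulfur and cannot be eliminated, bromination at either α-carbon leads to the same episulfone, and a lactone opened by hydroxide can re-close only onto O6 because O8 is silylated.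

Step 14
Reactants: 25 (1(10)Z,4E,6S,7S,8S,11S)-8-(tert-butyldimethylsilyloxy)-11-hydroxygermacra-1(10),4-dien-12,6-olide
Product: 26 (1(10)Z,4E,6S,7S,8S,11S)-8-(tert-butyldimethylsilyloxy)-11-[(2Z)-2-methylbut-2-enoyloxy]germacra-1(10),4-dien-12,6-olide
Conditions: angelic acid, 2,4,6-Cl3C6H2COCl, Et3N, toluene, 23 °C; added to 25 and LiN(SiMe3)2, THF, −78 to 0 °C
Reagents that add atoms: angelic acid C/C=C(/C)C(=O)O
Why: Yamaguchi-type acylation: the lithium alkoxide of the tertiary C11 alcohol attacks the angeloyl carbonyl of the mixed anhydride (the aroyl carbonyl is shielded by two ortho chlorines) at low temperature, which should avoid isomerization to the tiglate and leaves C11 unchanged because its C–O bond is not broken.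

Step 15
Reactants: 26 (1(10)Z,4E,6S,7S,8S,11S)-8-(tert-butyldimethylsilyloxy)-11-[(2Z)-2-methylbut-2-enoyloxy]germacra-1(10),4-dien-12,6-olide
Product: 27 (1(10)Z,4E,6S,7R,8S,11S)-8-hydroxy-11-[(2Z)-2-methylbut-2-enoyloxy]germacra-1(10),4-dien-12,6-olide
Conditions: HF·pyridine, pyridine, THF, 0 to 23 °C
Reagents that add atoms: none
Why: Fluoride-mediated desilylation under buffered acidic conditions should remove the silyl group without base-induced acyl migration of the angelate and without acid-induced transannular cyclization of the diene.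

Step 16
Reactants: 27 (1(10)Z,4E,6S,7R,8S,11S)-8-hydroxy-11-[(2Z)-2-methylbut-2-enoyloxy]germacra-1(10),4-dien-12,6-olide
Product: 28 (1(10)Z,4E,6S,7R,8S,11S)-8-acetoxy-11-[(2Z)-2-methylbut-2-enoyloxy]germacra-1(10),4-dien-12,6-olide (CNP0148966.1)
Conditions: Ac2O, pyridine, 4-(dimethylamino)pyridine (cat.), CH2Cl2, 0 to 23 °C
Reagents that add atoms: acetic anhydride CC(=O)OC(C)=O
Why: Nucleophile-catalysed acetylation of the only free (secondary) hydroxyl should give the target with all stereocentres unchanged.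

**Compound list**

1 | 5-chloropent-1-yne | ClCCCC#C | starting material
2 | [(1E)-5-chloro-2-methylpent-1-en-1-yl]dimethylalane | C[Al](C)/C=C(\C)CCCCl | intermediate
3 | lithium butyl[(1E)-5-chloro-2-methylpent-1-en-1-yl]dimethylaluminate | [Li+].CCCC[Al-](C)(C)/C=C(\C)CCCCl | intermediate
4 | (2E)-6-chloro-3-methylhex-2-en-1-ol | OC/C=C(\C)CCCCl | intermediate
5 | (2E)-6-chloro-3-methylhex-2-enal | O=C/C=C(\C)CCCCl | intermediate
6 | (S)-citramalic acid, (2S)-2-hydroxy-2-methylbutanedioic acid | C[C@](O)(CC(=O)O)C(=O)O | starting material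
7 | 2-[(4S)-2,2,4-trimethyl-5-oxo-1,3-dioxolan-4-yl]acetic acid | C[C@@]1(CC(=O)O)OC(C)(C)OC1=O | intermediate
8 | (4R)-4-benzyl-1,3-oxazolidin-2-one | O=C1N[C@H](Cc2ccccc2)CO1 | starting material
9 | 2-[(4S)-2,2,4-trimethyl-5-oxo-1,3-dioxolan-4-yl]acetic pivalic anhydride | C[C@@]1(CC(=O)OC(=O)C(C)(C)C)OC(C)(C)OC1=O | intermediate
10 | (4R)-4-benzyl-3-{2-[(4S)-2,2,4-trimethyl-5-oxo-1,3-dioxolan-4-yl]acetyl}-1,3-oxazolidin-2-one | C[C@@]1(CC(=O)N2[C@H](Cc3ccccc3)COC2=O)OC(C)(C)OC1=O | intermediate
11 | (4R)-4-benzyl-3-{(2R,3S,4E)-8-chloro-5-methyl-3-(trimethylsilyloxy)-2-[(4S)-2,2,4-trimethyl-5-oxo-1,3-dioxolan-4-yl]oct-4-enoyl}-1,3-oxazolidin-2-one | C[Si](C)(C)O[C@@H](/C=C(\C)CCCCl)[C@@H](C(=O)N1[C@H](Cc2ccccc2)COC1=O)[C@]1(C)OC(C)(C)OC1=O | intermediate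
12 | (4R)-4-benzyl-3-{(2R,3S,4E)-8-chloro-3-hydroxy-5-methyl-2-[(4S)-2,2,4-trimethyl-5-oxo-1,3-dioxolan-4-yl]oct-4-enoyl}-1,3-oxazolidin-2-one | O[C@@H](/C=C(\C)CCCCl)[C@@H](C(=O)N1[C@H](Cc2ccccc2)COC1=O)[C@]1(C)OC(C)(C)OC1=O | intermediate
13 | (4R)-4-benzyl-3-{(2S,3R,4S)-2-[(1E)-5-chloro-2-methylpent-1-en-1-yl]-4-hydroxy-4-methyl-5-oxooxolane-3-carbonyl}-1,3-oxazolidin-2-one | C[C@@]1(O)C(=O)O[C@@H](/C=C(\C)CCCCl)[C@H]1C(=O)N1[C@H](Cc2ccccc2)COC1=O | intermediate
14 | S-ethyl (2S,3R,4S)-2-[(1E)-5-chloro-2-methylpent-1-en-1-yl]-4-hydroxy-4-methyl-5-oxooxolane-3-carbothioate | C[C@@]1(O)C(=O)O[C@@H](/C=C(\C)CCCCl)[C@H]1C(=O)SCC | intermediate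
15 | (E)-prop-1-en-1-ylboronic acid | C/C=C/B(O)O | starting material
16 | (3S,4R,5S)-4-[(2E)-but-2-enoyl]-5-[(1E)-5-chloro-2-methylpent-1-en-1-yl]-3-hydroxy-3-methyloxolan-2-one | C[C@@]1(O)C(=O)O[C@@H](/C=C(\C)CCCCl)[C@H]1C(=O)/C=C/C | intermediate
17 | (3S,4R,5S)-4-[3-(acetylsulfanyl)butanoyl]-5-[(1E)-5-chloro-2-methylpent-1-en-1-yl]-3-hydroxy-3-methyloxolan-2-one (C10 epimers) | C[C@@]1(O)C(=O)O[C@@H](/C=C(\C)CCCCl)[C@H]1C(=O)CC(C)SC(C)=O | intermediate
18 | (3S,4R,5S)-4-[(1S)-3-(acetylsulfanyl)-1-hydroxybutyl]-5-[(1E)-5-chloro-2-methylpent-1-en-1-yl]-3-hydroxy-3-methyloxolan-2-one (C10 epimers) | C[C@@]1(O)C(=O)O[C@@H](/C=C(\C)CCCCl)[C@H]1[C@@H](O)CC(C)SC(C)=O | intermediate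
19 | (3S,4S,5S)-4-[(1S)-3-(acetylsulfanyl)-1-(tert-butyldimethylsilyloxy)butyl]-5-[(1E)-5-chloro-2-methylpent-1-en-1-yl]-3-hydroxy-3-methyloxolan-2-one (C10 epimers) | C[C@@]1(O)C(=O)O[C@@H](/C=C(\C)CCCCl)[C@H]1[C@@H](O[Si](C)(C)C(C)(C)C)CC(C)SC(C)=O | intermediate
20 | (3S,4S,5S)-4-[(1S)-1-(tert-butyldimethylsilyloxy)-3-sulfanylbutyl]-5-[(1E)-5-chloro-2-methylpent-1-en-1-yl]-3-hydroxy-3-methyloxolan-2-one (C10 epimers) | C[C@@]1(O)C(=O)O[C@@H](/C=C(\C)CCCCl)[C@H]1[C@@H](O[Si](C)(C)C(C)(C)C)CC(C)S | intermediate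
21 | (4E,6S,7S,8S,11S)-8-(tert-butyldimethylsilyloxy)-11-hydroxy-1,10-epithio-1,10-secogermacr-4-en-12,6-olide, eleven-membered cyclic sulfide cis-fused to the lactone (C10 epimers) | O[C@]1(C)C(=O)O[C@H]2/C=C(\C)CCCSC(C)C[C@H](O[Si](C)(C)C(C)(C)C)[C@H]21 | intermediate
22 | S,S-dioxide of 21, eleven-membered cyclic sulfone (C10 epimers) | O[C@]1(C)C(=O)O[C@H]2/C=C(\C)CCCS(=O)(=O)C(C)C[C@H](O[Si](C)(C)C(C)(C)C)[C@H]21 | intermediate
23 | 1-bromo derivative of sulfone 22 (C1 and C10 open) | O[C@]1(C)C(=O)O[C@H]2/C=C(\C)CCC(Br)S(=O)(=O)C(C)C[C@H](O[Si](C)(C)C(C)(C)C)[C@H]21 | intermediate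
24 | (4E,6S,7S,8S,11S)-8-(tert-butyldimethylsilyloxy)-11-hydroxy-1,10-epithiogermacr-4-en-12,6-olide S,S-dioxide, thiirane 1,1-dioxide cis-fused to the ten-membered ring | O[C@]1(C)C(=O)O[C@H]2/C=C(\C)CCC3S(=O)(=O)C3(C)C[C@H](O[Si](C)(C)C(C)(C)C)[C@H]21 | intermediate
25 | (1(10)Z,4E,6S,7S,8S,11S)-8-(tert-butyldimethylsilyloxy)-11-hydroxygermacra-1(10),4-dien-12,6-olide | O[C@]1(C)C(=O)O[C@H]2/C=C(\C)CC/C=C(/C)C[C@H](O[Si](C)(C)C(C)(C)C)[C@H]21 | intermediate
26 | (1(10)Z,4E,6S,7S,8S,11S)-8-(tert-butyldimethylsilyloxy)-11-[(2Z)-2-methylbut-2-enoyloxy]germacra-1(10),4-dien-12,6-olide | C/C=C(/C)C(=O)O[C@]1(C)C(=O)O[C@H]2/C=C(\C)CC/C=C(/C)C[C@H](O[Si](C)(C)C(C)(C)C)[C@H]21 | intermediate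
27 | (1(10)Z,4E,6S,7R,8S,11S)-8-hydroxy-11-[(2Z)-2-methylbut-2-enoyloxy]germacra-1(10),4-dien-12,6-olide | C/C=C(/C)C(=O)O[C@]1(C)C(=O)O[C@H]2/C=C(\C)CC/C=C(/C)C[C@H](O)[C@H]21 | intermediate
28 | (1(10)Z,4E,6S,7R,8S,11S)-8-acetoxy-11-[(2Z)-2-methylbut-2-enoyloxy]germacra-1(10),4-dien-12,6-olide, 6,7-cis-fused lactone (CNP0148966.1) | C/C=C(/C)C(=O)O[C@]1(C)C(=O)O[C@H]2/C=C(\C)CC/C=C(/C)C[C@H](OC(C)=O)[C@H]21 | target

**Count and risks**

Total step count: 16. Longest linear sequence: 14 steps (steps 3 to 16 from (S)-citramalic acid; steps 1 and 2 make the aldehyde used in step 5).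

Steps most likely to fail:

1. Step 13 (ring contraction). Hydroxide may open the lactone or the in situ bromination may lag, and the episulfone may equilibrate, so that conversion and control of the C1=C10 geometry are lost. Fallback (stepwise ring contraction through an isolated halo sulfone): sulfone 22 is deprotonated at C1 with LiN(i-Pr)2 in THF at −78 °C (one further equivalent for the C11 hydroxyl) and chlorinated with C2Cl6 to the α-chloro sulfone F1. F1 is isolated and treated with KOt-Bu in THF at −78 °C; 1,3-elimination and SO2 loss under these hydroxide-free, kinetically controlled conditions should give 25, where the route is rejoined.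

2. Step 5 (anti aldol). Soft enolization of the imide, whose α-carbon is flanked by a quaternary centre, may be slow, and the facial preference of the auxiliary may be opposed by C11, which would erode anti/syn and facial selectivity. Fallback (boron thioester aldol without auxiliary): acid 7 is converted with EtSH, dicyclohexylcarbodiimide and 4-(dimethylamino)pyridine into the S-ethyl thioester F2. Enolization with (c-C6H11)2BCl and Et3N in Et2O at −78 °C should give the (E)-enol borinate, whose chair-type addition to aldehyde 5 should give the anti adduct, hydroxy thioester F3, with facial control by the quaternary C11 centre. Lactonization of F3 with pyridinium p-toluenesulfonate leads to thioester 14, where the route is rejoined; steps 4 and 6 are then not needed.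

3. Step 11 (closure of the eleven-membered ring). Intermolecular S-alkylation may outrun ring closure and give dimers and oligomers. Fallback (reversible ring closure by conjugate addition): enone 16 is treated with KSAc in DMF to give the thioacetate F4, in which sulfur has replaced the chloride at C1. Hydrazinium acetate frees the thiol F5, which under Et3N catalysis at high dilution should add reversibly to C10 of the enone to give the macrocyclic β-sulfanyl ketone F6, open-chain oligomers being able to revert. Reduction as in step 9 should give the alcohol F7, and silylation as in step 10 gives sulfide 21, where the route is rejoined.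

**Further compounds**

F1 | step 13 | 1-chloro derivative of sulfone 22 (C1 and C10 open) | O[C@]1(C)C(=O)O[C@H]2/C=C(\C)CCC(Cl)S(=O)(=O)C(C)C[C@H](O[Si](C)(C)C(C)(C)C)[C@H]21
F2 | step 5 | S-ethyl 2-[(4S)-2,2,4-trimethyl-5-oxo-1,3-dioxolan-4-yl]ethanethioate | C[C@@]1(CC(=O)SCC)OC(C)(C)OC1=O
F3 | step 5 | S-ethyl (2R,3S,4E)-8-chloro-3-hydroxy-5-methyl-2-[(4S)-2,2,4-trimethyl-5-oxo-1,3-dioxolan-4-yl]oct-4-enethioate | O[C@@H](/C=C(\C)CCCCl)[C@@H](C(=O)SCC)[C@]1(C)OC(C)(C)OC1=O
F4 | step 11 | (3S,4R,5S)-5-[(1E)-5-(acetylsulfanyl)-2-methylpent-1-en-1-yl]-4-[(2E)-but-2-enoyl]-3-hydroxy-3-methyloxolan-2-one | C[C@@]1(O)C(=O)O[C@@H](/C=C(\C)CCCSC(C)=O)[C@H]1C(=O)/C=C/C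
F5 | step 11 | (3S,4R,5S)-4-[(2E)-but-2-enoyl]-3-hydroxy-3-methyl-5-[(1E)-2-methyl-5-sulfanylpent-1-en-1-yl]oxolan-2-one | C[C@@]1(O)C(=O)O[C@@H](/C=C(\C)CCCS)[C@H]1C(=O)/C=C/C
F6 | step 11 | (4E,6S,7R,11S)-11-hydroxy-8-oxo-1,10-epithio-1,10-secogermacr-4-en-12,6-olide (C10 epimers) | O[C@]1(C)C(=O)O[C@H]2/C=C(\C)CCCSC(C)CC(=O)[C@H]21
F7 | step 11 | (4E,6S,7R,8S,11S)-8,11-dihydroxy-1,10-epithio-1,10-secogermacr-4-en-12,6-olide (C10 epimers) | O[C@]1(C)C(=O)O[C@H]2/C=C(\C)CCCSC(C)C[C@H](O)[C@H]21
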